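**Numbering used:** chain C1 (ester carbonyl) to C10 (CH2 on the central furan). Ring B is the central 2,4‑disubstituted furan (O1', C2' carrying the CH2–3‑furyl group, C4' carrying C10). Ring A is the terminal 3‑furyl ring.

## Retrosynthetic overview

1. Key cut at the unactivated C4–C5 sp3–sp3 bond, turning both sides into carboxylic acids. C1–C4 with the C3 methyl stereocentre is methyl hydrogen (R)‑3‑methylglutarate minus CO2, and C5–C10 with both furans is the γ,δ‑unsaturated acid 15. The two are joined as N‑hydroxyphthalimide esters by Ni‑electrocatalytic doubly decarboxylative coupling; the cathodic conditions spare furan rings A and B and C7=C8, which an anodic Kolbe coupling would not.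
2. The C5 carboxyl and the (E)‑C7(CH3)=C8 olefin of 15 are together the retron of a Johnson–Claisen [3,3] shift of isopropenyl carbinol 11, which forms C5–C6 and fixes the alkene geometry in one step.
3. Carbinol 11 comes from aldehyde 9, and 9 from bromide 5 by Br/Li exchange and oxetane opening (C8–C10).
4. No ring is formed in the route. Ring B is bought with its 2,4‑pattern as 4‑bromofuran‑2‑carbaldehyde and ring A as 3‑bromofuran; the bridging CH2 comes from carbonyl addition and ionic deoxygenation.

Key step: step 9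

**Assumption:** methyl hydrogen (R)‑3‑methylglutarate (17) is taken as a purchasable enantiopure half‑ester (the half‑ester of enzymatic desymmetrisation of the 3‑methylglutaric diester); it supplies C3 with its final configuration.

## Route

**Step 1**
Reactants: 1 3‑bromofuran; 2 4‑bromofuran‑2‑carbaldehyde
Product: 4 (4‑bromofuran‑2‑yl)(furan‑3‑yl)methanol (racemic), via furan‑3‑yllithium 3 (not isolated)
Conditions: n‑BuLi (1.0 equiv), Et2O, −78 °C, 30 min; then 2 in THF, −78 °C; H2O quench
Reagents that add atoms: none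
Why: Br/Li exchange gives 3‑furyllithium, which is positionally stable at −78 °C and adds 1,2 to the aldehyde (organolithium carbonyl addition) much faster than it can exchange with the ring bromide of 2; the racemic carbinol centre is erased in step 2.

**Step 2**
Reactants: 4 (4‑bromofuran‑2‑yl)(furan‑3‑yl)methanol
Product: 5 4‑bromo‑2‑(furan‑3‑ylmethyl)furan
Conditions: Et3SiH (3 equiv), TFA (1.5 equiv), CH2Cl2, −40 → 0 °C
Reagents that add atoms: none
Why: Ionic hydrogenation of a diaryl carbinol: ionisation gives a cation stabilised by both furans, and excess silane at low temperature should trap it by hydride transfer before it alkylates a furan, leaving the C–Br bond untouched.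

**Step 3**
Reactants: 5 4‑bromo‑2‑(furan‑3‑ylmethyl)furan; 6 oxetane
Product: 8 3‑[5‑(furan‑3‑ylmethyl)furan‑3‑yl]propan‑1‑ol, via 5‑(furan‑3‑ylmethyl)furan‑3‑yllithium 7 (not isolated)
Conditions: t‑BuLi (2.05 equiv), Et2O, −78 °C, 15 min; oxetane (2 equiv), then BF3·OEt2 (1.5 equiv), −78 °C; aq. NaHCO3
Reagents that add atoms: none
Why: Br/Li exchange with t‑BuLi at −78 °C is faster than any deprotonation, and the aryllithium opens BF3‑activated oxetane at a CH2–O carbon (Lewis‑acid‑promoted oxetane opening by an organolithium), installing C10–C8 as a 3‑hydroxypropyl chain at C4' of ring B.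

**Step 4**
Reactants: 8 3‑[5‑(furan‑3‑ylmethyl)furan‑3‑yl]propan‑1‑ol
Product: 9 3‑[5‑(furan‑3‑ylmethyl)furan‑3‑yl]propanal
Conditions: Dess–Martin periodinane (1.2 equiv), CH2Cl2, 0 °C → rt
Reagents that add atoms: none
Why: Dess–Martin oxidation converts the primary alcohol into the aldehyde under near‑neutral conditions that the furans and the bis‑furyl CH2 tolerate.

**Step 5**
Reactants: 9 3‑[5‑(furan‑3‑ylmethyl)furan‑3‑yl]propanal; 10 isopropenylmagnesium bromide
Product: 11 1‑[5‑(furan‑3‑ylmethyl)furan‑3‑yl]‑4‑methylpent‑4‑en‑3‑ol (racemic)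
Conditions: THF, −78 → 0 °C; aq. NH4Cl
Reagents that add atoms: none
Why: Grignard 1,2‑addition to the unhindered aldehyde gives the 2‑methylallylic carbinol; it is racemic, which does not matter because this carbon (C8) becomes sp2 in step 6.

**Step 6**
Reactants: 11 1‑[5‑(furan‑3‑ylmethyl)furan‑3‑yl]‑4‑methylpent‑4‑en‑3‑ol; 12 triethyl orthoacetate
Product: 15 (4E)‑7‑[5‑(furan‑3‑ylmethyl)furan‑3‑yl]‑4‑methylhept‑4‑enoic acid, via mixed ketene acetal 13 (not isolated), via ethyl ester 14 (not isolated)
Conditions: MeC(OEt)3 (6 equiv), EtCO2H (5 mol%), 138 °C, EtOH distilled off; concentrate; then LiOH·H2O, THF/MeOH/H2O, rt; cold 1 M HCl to pH 4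
Reagents that add atoms: lithium hydroxide, [Li+].[OH-]
Why: Johnson–Claisen rearrangement through a chair transition state with the CH2CH2‑furyl substituent equatorial (the axial placement clashes 1,3‑diaxially with the ethoxy group) should form the C5–C6 bond and the (E)‑C7(CH3)=C8 alkene together, and the crude ester is saponified in the same operation.

**Step 7**
Reactants: 15 (4E)‑7‑[5‑(furan‑3‑ylmethyl)furan‑3‑yl]‑4‑methylhept‑4‑enoic acid
Product: 16 1,3‑dioxoisoindolin‑2‑yl (4E)‑7‑[5‑(furan‑3‑ylmethyl)furan‑3‑yl]‑4‑methylhept‑4‑enoate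
Conditions: N‑hydroxyphthalimide (1.1 equiv), DIC (1.1 equiv), DMAP (5 mol%), CH2Cl2, rt
Reagents that add atoms: N‑hydroxyphthalimide, ON1C(=O)c2ccccc2C1=O
Why: Carbodiimide (Steglich‑type) esterification with N‑hydroxyphthalimide gives the redox‑active ester under neutral conditions.

**Step 8**
Reactants: 17 methyl hydrogen (R)‑3‑methylglutarate [(3R)‑5‑methoxy‑3‑methyl‑5‑oxopentanoic acid]
Product: 18 1‑(1,3‑dioxoisoindolin‑2‑yl) 5‑methyl (3S)‑3‑methylpentanedioate
Conditions: N‑hydroxyphthalimide (1.1 equiv), DIC (1.1 equiv), DMAP (5 mol%), CH2Cl2, rt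
Reagents that add atoms: N‑hydroxyphthalimide, ON1C(=O)c2ccccc2C1=O
Why: The same carbodiimide esterification activates only the free acid; the stereocentre is β to both carbonyls and no bond to it is touched, so the descriptor changes from R to S only because the CIP priorities of the two arms swap.

**Step 9 (key step)**
Reactants: 16 1,3‑dioxoisoindolin‑2‑yl (4E)‑7‑[5‑(furan‑3‑ylmethyl)furan‑3‑yl]‑4‑methylhept‑4‑enoate; 18 1‑(1,3‑dioxoisoindolin‑2‑yl) 5‑methyl (3S)‑3‑methylpentanedioate (3 equiv)
Product: 19 methyl (3R,7E)‑10‑[5‑(furan‑3‑ylmethyl)furan‑3‑yl]‑3,7‑dimethyldec‑7‑enoate (target)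
Conditions: NiCl2·6H2O (20 mol%), 2,2':6',2''‑terpyridine (20 mol%), AgNO3 (30 mol%, silver‑coated cathode formed in situ), NaI, NMP, undivided cell, (+)Mg/(−)RVC, constant current, rt; aq. NH4Cl
Reagents that add atoms: none
Why: Single‑electron reduction of each phthalimide ester triggers loss of CO2 and phthalimide anion to give the primary radicals at C5 (from 16) and C4 (from 18); low‑valent Ni(terpyridine) captures one radical as an alkyl–nickel species, captures the second, and reductive elimination forms the C4–C5 bond, with the Mg anode supplying the electrons. The closest known reaction type is the Ni‑electrocatalytic doubly decarboxylative C(sp3)–C(sp3) cross‑coupling of two redox‑active esters, established for primary–primary pairs as a reductive surrogate of the mixed Kolbe electrolysis. No ring is closed and no stereocentre is created: C3 is a spectator carbon next to the C4 radical and keeps the R configuration bought in 17. The step needs cross‑ over homo‑coupling, which the threefold excess of the cheap partner 18 should secure, its symmetrical diester dimer being separable by polarity. It also needs retention of the E‑alkene, which should hold because 3‑exo closure of the homoallylic C5 radical onto C7 is slow and reversible compared with capture by nickel. Because the chemistry is cathodic, the two electron‑rich furans, the bis‑furyl CH2 and the trisubstituted alkene should pass unchanged, and the target is reached without protecting groups or redox adjustments.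

## Compound list

1 | 3‑bromofuran | Brc1ccoc1 | starting material
2 | 4‑bromofuran‑2‑carbaldehyde | O=Cc1cc(Br)co1 | starting material
3 | furan‑3‑yllithium | [Li]c1ccoc1 | intermediate (not isolated)
4 | (4‑bromofuran‑2‑yl)(furan‑3‑yl)methanol (racemic) | OC(c1ccoc1)c1cc(Br)co1 | intermediate
5 | 4‑bromo‑2‑(furan‑3‑ylmethyl)furan | Brc1coc(Cc2ccoc2)c1 | intermediate
6 | oxetane | C1COC1 | starting material
7 | 5‑(furan‑3‑ylmethyl)furan‑3‑yllithium | [Li]c1coc(Cc2ccoc2)c1 | intermediate (not isolated)
8 | 3‑[5‑(furan‑3‑ylmethyl)furan‑3‑yl]propan‑1‑ol | OCCCc1coc(Cc2ccoc2)c1 | intermediate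
9 | 3‑[5‑(furan‑3‑ylmethyl)furan‑3‑yl]propanal | O=CCCc1coc(Cc2ccoc2)c1 | intermediate
10 | isopropenylmagnesium bromide | CC(=C)[Mg]Br | starting material
11 | 1‑[5‑(furan‑3‑ylmethyl)furan‑3‑yl]‑4‑methylpent‑4‑en‑3‑ol (racemic) | CC(=C)C(O)CCc1coc(Cc2ccoc2)c1 | intermediate
12 | triethyl orthoacetate | CCOC(C)(OCC)OCC | starting material
13 | mixed ketene acetal, 4‑{3‑[(1‑ethoxyvinyl)oxy]‑4‑methylpent‑4‑en‑1‑yl}‑2‑(furan‑3‑ylmethyl)furan | C=C(OCC)OC(CCc1coc(Cc2ccoc2)c1)C(C)=C | intermediate (not isolated)
14 | ethyl (4E)‑7‑[5‑(furan‑3‑ylmethyl)furan‑3‑yl]‑4‑methylhept‑4‑enoate | CCOC(=O)CC/C(C)=C/CCc1coc(Cc2ccoc2)c1 | intermediate (not isolated)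
15 | (4E)‑7‑[5‑(furan‑3‑ylmethyl)furan‑3‑yl]‑4‑methylhept‑4‑enoic acid | OC(=O)CC/C(C)=C/CCc1coc(Cc2ccoc2)c1 | intermediate
16 | 1,3‑dioxoisoindolin‑2‑yl (4E)‑7‑[5‑(furan‑3‑ylmethyl)furan‑3‑yl]‑4‑methylhept‑4‑enoate | O=C(CC/C(C)=C/CCc1coc(Cc2ccoc2)c1)ON1C(=O)c2ccccc2C1=O | intermediate
17 | methyl hydrogen (R)‑3‑methylglutarate, (3R)‑5‑methoxy‑3‑methyl‑5‑oxopentanoic acid | COC(=O)C[C@H](C)CC(=O)O | starting material
18 | 1‑(1,3‑dioxoisoindolin‑2‑yl) 5‑methyl (3S)‑3‑methylpentanedioate | COC(=O)C[C@H](C)CC(=O)ON1C(=O)c2ccccc2C1=O | intermediate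
19 | methyl (3R,7E)‑10‑[5‑(furan‑3‑ylmethyl)furan‑3‑yl]‑3,7‑dimethyldec‑7‑enoate | COC(=O)C[C@H](C)CCC/C(C)=C/CCc1coc(Cc2ccoc2)c1 | target

## Step count

Total steps: 9. Longest linear sequence: 8 (steps 1–7, then 9); step 8 is a one‑step side branch.

## Three steps most likely to fail

**Step 9 (key step).** The two radicals may pair statistically or be reduced to alkanes faster than nickel mediates the cross‑coupling, and reversible cyclisation of the homoallylic radical could erode the alkene geometry. The fallback forms the neighbouring C3–C4 bond instead and sets C3 by catalyst control. It sets out from acid 15. LiAlH4 in THF at 0 °C should reduce it to (4E)‑7‑[5‑(furan‑3‑ylmethyl)furan‑3‑yl]‑4‑methylhept‑4‑en‑1‑ol F1, whose carbinol carbon is now C4. CBr4/PPh3 in CH2Cl2 (Appel reaction) should give 4‑[(3E)‑7‑bromo‑4‑methylhept‑3‑en‑1‑yl]‑2‑(furan‑3‑ylmethyl)furan F2. Magnesium in THF converts this into [(4E)‑7‑[5‑(furan‑3‑ylmethyl)furan‑3‑yl]‑4‑methylhept‑4‑en‑1‑yl]magnesium bromide F3. A CuI/Tol‑BINAP‑catalysed asymmetric conjugate addition of F3 to methyl (E)‑but‑2‑enoate (t‑BuOMe, −40 °C, ligand antipode chosen for the 3R product) then returns to the route at 19.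

**Step 2.** The doubly furan‑stabilised cation may alkylate furan α‑positions (Friedel–Crafts oligomerisation) faster than it takes up hydride, and the acid may degrade the furans. The fallback avoids any cation and sets out from aldehyde 2. Condensation with tosylhydrazide in MeOH at rt should give N'‑[(E)‑(4‑bromofuran‑2‑yl)methylidene]‑4‑methylbenzenesulfonohydrazide F4. Metal‑free reductive coupling of F4 with furan‑3‑ylboronic acid (K2CO3, dioxane, 110 °C; diazo formation, 1,2‑shift from boron to carbon with loss of N2, protodeboronation) should give the diheteroarylmethane directly. No transition metal is present, so the ring bromide is not at risk. The route is rejoined at 5.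

**Step 3.** The 3‑furyllithium may move its charge by proton transfer (to a furan α‑position or to the doubly activated bridging CH2) or be degraded by BF3 before it opens the oxetane. The fallback replaces the organolithium by a cross‑coupling and sets out from bromide 5. Negishi coupling with [2‑(1,3‑dioxolan‑2‑yl)ethyl]zinc bromide (Pd(OAc)2/SPhos, THF, 40 °C) should give 2‑{2‑[5‑(furan‑3‑ylmethyl)furan‑3‑yl]ethyl}‑1,3‑dioxolane F5. Mild acetal hydrolysis (AcOH/H2O/THF, 40 °C) then gives the aldehyde, returning to the route at 9 and bypassing 7, 8 and step 4.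

## Further compounds

F1 | step 9 | (4E)‑7‑[5‑(furan‑3‑ylmethyl)furan‑3‑yl]‑4‑methylhept‑4‑en‑1‑ol | OCCC/C(C)=C/CCc1coc(Cc2ccoc2)c1
F2 | step 9 | 4‑[(3E)‑7‑bromo‑4‑methylhept‑3‑en‑1‑yl]‑2‑(furan‑3‑ylmethyl)furan | BrCCC/C(C)=C/CCc1coc(Cc2ccoc2)c1
F3 | step 9 | [(4E)‑7‑[5‑(furan‑3‑ylmethyl)furan‑3‑yl]‑4‑methylhept‑4‑en‑1‑yl]magnesium bromide | Br[Mg]CCC/C(C)=C/CCc1coc(Cc2ccoc2)c1
F4 | step 2 | N'‑[(E)‑(4‑bromofuran‑2‑yl)methylidene]‑4‑methylbenzenesulfonohydrazide | Cc1ccc(cc1)S(=O)(=O)N/N=C/c1cc(Br)co1
F5 | step 3 | 2‑{2‑[5‑(furan‑3‑ylmethyl)furan‑3‑yl]ethyl}‑1,3‑dioxolane | C1COC(CCc2coc(Cc3ccoc3)c2)O1
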